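C1 bears the OH, C2 the tricosyl chain, C4 and C6 the OMe groups. The retrosynthesis masks C1–OH as a benzyl ether, returns the arene to a cyclohexane-1,3-dione (C4, C6 = C=O), adds a carboxyl at C3, then cuts ring bonds C2–C3 and C4–C5.
Enabling feature: in the single benzene ring the oxygens on C4 and C6 are 1,3-related, the neighbouring C1 is also oxygenated and C2 holds the chain. C5–C6–C1–C2 is therefore a 3-alkoxyalk-3-en-2-one, and C3–C4 is the CH–C(=O) arm of a malonate.
The enone is cut at C1=C2 into tetracosanal and an α-benzyloxy-β-ketophosphonate. The phosphonate is cut at its C–O bond into a diazophosphonate and benzyl alcohol.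
Forward: the chain is joined first by olefination and the only ring closes around it. The spare ester is then removed, the ring is aromatised with methyl ether formation at C4 and C6, and the benzyl group goes last.
Stereochemistry: the target has none. The sp3 centres and the olefin geometry that arise on the way are erased on aromatisation and need no control.

Key step: step 4

Assumption: the target SMILES holds no stereocentre and no stereogenic double bond, so the compound is achiral and no enantioselective step is needed. The 1,3-dicarbonyl compounds are drawn as keto forms, although they should be largely enolised.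

Step 1
Reactants: 1 1-tetracosanol
Product: 2 tetracosanal
Conditions: IBX (1.5 equiv), EtOAc, 80 °C; filtered hot
Reagents that add atoms: none
Why: IBX oxidation of a primary alcohol stops at the aldehyde, hot ethyl acetate keeps the waxy C24 substrate dissolved, and the spent iodine(III) acid is removed by filtration.

Step 2
Reactants: 3 dimethyl (1-diazo-2-oxopropyl)phosphonate; 4 benzyl alcohol
Product: 5 dimethyl [1-(benzyloxy)-2-oxopropyl]phosphonate (racemic)
Conditions: Rh2(OAc)4 (1 mol %), 4 (1.5 equiv), 1,2-dichloroethane, 80 °C, slow addition of 3
Reagents that add atoms: none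
Why: Rhodium(II)-carbenoid O–H insertion of an α-diazo-β-ketophosphonate into a primary alcohol places the benzyloxy group on the carbon between C=O and P, which avoids any regiochemical question of ketone enolisation, and the new racemic centre disappears in step 3.

Step 3
Reactants: 5 dimethyl [1-(benzyloxy)-2-oxopropyl]phosphonate; 2 tetracosanal
Product: 6 (Z)-3-(benzyloxy)heptacos-3-en-2-one
Conditions: NaH (1.05 equiv), THF, 0 °C; then 2 in warm THF, 0 to 40 °C
Reagents that add atoms: none
Why: Horner–Wadsworth–Emmons olefination with a fully preformed stabilised anion leaves no free base to enolise the aldehyde and should favour the isomer with the chain trans to the acetyl group (Z), while any E isomer can be carried on because both converge in step 4.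

Step 4
Reactants: 6 (Z)-3-(benzyloxy)heptacos-3-en-2-one; 7 dimethyl malonate
Product: 9 methyl 3-(benzyloxy)-4,6-dioxo-2-tricosylcyclohexane-1-carboxylate (diastereomer mixture), via acyclic Michael adduct 8 (not isolated)
Conditions: 7 (1.5 equiv), NaOMe (1.5 equiv), MeOH–THF, concentrated, 65 °C, Ar; then 1 M HCl, 0 °C
Reagents that add atoms: none
Why: Proposed new method: sodium dimethyl malonate should add to the chain-bearing β-carbon of 6 (bond C2–C3) to give 8, proton transfer then exposes the methyl-ketone enolate, whose CH2 carbon acylates on one malonate ester (bond C4–C5) with loss of methoxide, and immediate deprotonation of the new 1,3-dione makes the sequence irreversible and drains a possibly unfavourable Michael equilibrium. The closest known reaction type is the malonate Michael–Claisen (Dieckmann-type) annulation of simple alk-3-en-2-ones to 5-alkylcyclohexane-1,3-diones used for alkylresorcinols; untested is an acyclic enone whose α-carbon carries an ether oxygen, which lowers the electrophilicity of the β-carbon and is answered by excess malonate, high concentration and reflux. The ring closes in a 6-(enolendo)-exo-trig mode, because both enolate carbons (C5, C6) end up inside the ring while the ester C=O stays outside it. Three sp3 centres (C1, C2, C3) arise without control as an epimerisable mixture, which is harmless because all are sp2 after step 6. The step needs 1,4- rather than 1,2-addition and closure from the methyl side alone: the soft, reversibly adding malonate anion secures the first, and ring size secures the second, since the enolate on the benzyloxy side could only form a four-membered ring. Benzyl alcohol has no E1cB exit, because the only C–H next to the benzyloxy-bearing carbon (C2–H) is not α to a carbonyl group in 8 or 9.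

Step 5
Reactants: 9 methyl 3-(benzyloxy)-4,6-dioxo-2-tricosylcyclohexane-1-carboxylate
Product: 11 4-(benzyloxy)-5-tricosylcyclohexane-1,3-dione (diastereomer mixture), via beta-keto acid 10 (not isolated)
Conditions: 2 M aq NaOH, MeOH–THF, 65 °C, Ar; then HCl to pH 2, 60 °C
Reagents that add atoms: none
Why: Ester saponification followed by decarboxylation of the β-keto acid is the classical end of cyclohexane-1,3-dione syntheses, the dione being shielded from retro-Claisen cleavage as its enolate and the benzyl ether being inert to both media.

Step 6
Reactants: 11 4-(benzyloxy)-5-tricosylcyclohexane-1,3-dione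
Product: 12 2-(benzyloxy)-1,5-dimethoxy-3-tricosylbenzene
Conditions: I2 (2 equiv), MeOH–1,2-dichloroethane, 65 °C; aq Na2S2O3
Reagents that add atoms: methanol, CO
Why: In the iodine–methanol oxidative aromatisation of cyclohexane-1,3-diones to resorcinol dimethyl ethers, the HI formed in situ catalyses enol-ether and ketal formation with methanol and α-iodination with loss of HI supplies the missing unsaturation, so C4 and C6 emerge as OMe while C1 keeps its benzyl ether.

Step 7
Reactants: 12 2-(benzyloxy)-1,5-dimethoxy-3-tricosylbenzene
Product: 13 2,4-dimethoxy-6-tricosylphenol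
Conditions: H2 (1 atm), 10 % Pd/C, EtOAc–THF, rt; work-up under Ar
Reagents that add atoms: none
Why: Catalytic hydrogenolysis cleaves only the benzylic C–O bond, while the methyl ethers, the arene and the saturated chain are inert.

Compound list
1 | 1-tetracosanol | CCCCCCCCCCCCCCCCCCCCCCCCO | starting material
2 | tetracosanal | CCCCCCCCCCCCCCCCCCCCCCCC=O | intermediate
3 | dimethyl (1-diazo-2-oxopropyl)phosphonate | CC(=O)C(=[N+]=[N-])P(=O)(OC)OC | starting material
4 | benzyl alcohol | OCc1ccccc1 | starting material
5 | dimethyl [1-(benzyloxy)-2-oxopropyl]phosphonate (racemic) | CC(=O)C(OCc1ccccc1)P(=O)(OC)OC | intermediate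
6 | (Z)-3-(benzyloxy)heptacos-3-en-2-one | CCCCCCCCCCCCCCCCCCCCCCC/C=C(\OCc1ccccc1)C(C)=O | intermediate
7 | dimethyl malonate | COC(=O)CC(=O)OC | starting material
8 | dimethyl 2-[3-(benzyloxy)-2-oxoheptacosan-4-yl]propanedioate (diastereomer mixture, not isolated) | CCCCCCCCCCCCCCCCCCCCCCCC(C(OCc1ccccc1)C(C)=O)C(C(=O)OC)C(=O)OC | intermediate
9 | methyl 3-(benzyloxy)-4,6-dioxo-2-tricosylcyclohexane-1-carboxylate (diastereomer mixture) | CCCCCCCCCCCCCCCCCCCCCCCC1C(C(=O)OC)C(=O)CC(=O)C1OCc1ccccc1 | intermediate
10 | 3-(benzyloxy)-4,6-dioxo-2-tricosylcyclohexane-1-carboxylic acid (not isolated) | CCCCCCCCCCCCCCCCCCCCCCCC1C(C(=O)O)C(=O)CC(=O)C1OCc1ccccc1 | intermediate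
11 | 4-(benzyloxy)-5-tricosylcyclohexane-1,3-dione (diastereomer mixture) | CCCCCCCCCCCCCCCCCCCCCCCC1CC(=O)CC(=O)C1OCc1ccccc1 | intermediate
12 | 2-(benzyloxy)-1,5-dimethoxy-3-tricosylbenzene | CCCCCCCCCCCCCCCCCCCCCCCc1cc(OC)cc(OC)c1OCc1ccccc1 | intermediate
13 | 2,4-dimethoxy-6-tricosylphenol | CCCCCCCCCCCCCCCCCCCCCCCc1cc(OC)cc(OC)c1O | target

Total step count: 7
Longest linear sequence: 6 steps (1 → 2 → 6 → 9 → 11 → 12 → 13; the branch from 3 through 5 is equally long)

Steps most likely to fail

**Step 4.** The ether oxygen on the α-carbon feeds electron density to the β-carbon, so conjugate addition may be slow. Retro-Michael reaction, γ-deprotonation with deconjugation, and self-condensation of the methyl ketone could then outrun ring closure.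

The fallback uses known chemistry only. It keeps the malonate annulation but no longer carries the C1 oxygen through it, placing that oxygen on the finished arene instead.
- It sets out from 2. Wittig olefination with 1-(triphenylphosphoranylidene)propan-2-one should give (E)-heptacos-3-en-2-one F1.
- F1 undergoes the standard annulation with 7 and NaOMe to methyl 2,4-dioxo-6-tricosylcyclohexane-1-carboxylate F2.
- Saponification and decarboxylation give 5-tricosylcyclohexane-1,3-dione F3, and iodine–methanol aromatisation gives 1,3-dimethoxy-5-tricosylbenzene F4.
- Vilsmeier–Haack formylation attacks 5-alkylresorcinol dimethyl ethers para to one methoxy group and ortho to the chain. It should give 2,4-dimethoxy-6-tricosylbenzaldehyde F5.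
- Baeyer–Villiger (Dakin-type) oxidation with mCPBA gives 2,4-dimethoxy-6-tricosylphenyl formate F6.
- Hydrolysis with aqueous NaOH and acidic work-up comes back to the route at 13.

**Step 6.** Prolonged heating in methanolic HI may cause several problems:
- exchange or cleavage of the benzyl group through the enediol ether tautomer;
- elimination of benzyl alcohol at the dienol-ether stage, driven by aromatisation;
- incomplete ether formation at one oxygen;
- iodination of the very electron-rich ring.

The fallback sets out from 9 and aromatises before the ester is removed, so that oxidation and methylation are separated.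
- Bromine (1 equiv) in DMF at 0 °C, then 80 °C, brominates and dehydrobrominates the enolised β-keto ester. This is the established entry to alkylresorcylates, and it should give methyl 3-(benzyloxy)-4,6-dihydroxy-2-tricosylbenzoate F7.
- Refluxing aqueous-methanolic NaOH followed by acidification saponifies and decarboxylates the resorcylate to 4-(benzyloxy)-5-tricosylbenzene-1,3-diol F8.
- Williamson methylation of both phenols (MeI, K2CO3, acetone), under basic conditions that cannot touch the benzyl ether, comes back to the route at 12.

**Step 3.** The α-oxygenated, fully substituted phosphonate anion may olefinate slowly. Enolisation and self-aldol reaction of the poorly soluble aldehyde could then compete.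

The fallback replaces the olefination by an aldol addition and elimination.
- It sets out from 2. 1-(Benzyloxy)propan-2-one is enolised softly with TiCl4 and iPr2NEt in CH2Cl2. Chelation by the benzyloxy oxygen should direct deprotonation to the oxygenated carbon.
- Addition of the resulting enolate to 2 gives 3-(benzyloxy)-4-hydroxyheptacosan-2-one F9.
- MsCl and Et3N give 3-(benzyloxy)-2-oxoheptacosan-4-yl methanesulfonate F10.
- E1cB elimination with DBU comes back to the route at 6.

Further compounds
F1 | step 4 | (E)-heptacos-3-en-2-one | CCCCCCCCCCCCCCCCCCCCCCC/C=C/C(C)=O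
F2 | step 4 | methyl 2,4-dioxo-6-tricosylcyclohexane-1-carboxylate | CCCCCCCCCCCCCCCCCCCCCCCC1CC(=O)CC(=O)C1C(=O)OC
F3 | step 4 | 5-tricosylcyclohexane-1,3-dione | CCCCCCCCCCCCCCCCCCCCCCCC1CC(=O)CC(=O)C1
F4 | step 4 | 1,3-dimethoxy-5-tricosylbenzene | CCCCCCCCCCCCCCCCCCCCCCCc1cc(OC)cc(OC)c1
F5 | step 4 | 2,4-dimethoxy-6-tricosylbenzaldehyde | CCCCCCCCCCCCCCCCCCCCCCCc1cc(OC)cc(OC)c1C=O
F6 | step 4 | 2,4-dimethoxy-6-tricosylphenyl formate | CCCCCCCCCCCCCCCCCCCCCCCc1cc(OC)cc(OC)c1OC=O
F7 | step 6 | methyl 3-(benzyloxy)-4,6-dihydroxy-2-tricosylbenzoate | CCCCCCCCCCCCCCCCCCCCCCCc1c(C(=O)OC)c(O)cc(O)c1OCc1ccccc1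
F8 | step 6 | 4-(benzyloxy)-5-tricosylbenzene-1,3-diol | CCCCCCCCCCCCCCCCCCCCCCCc1cc(O)cc(O)c1OCc1ccccc1
F9 | step 3 | 3-(benzyloxy)-4-hydroxyheptacosan-2-one | CCCCCCCCCCCCCCCCCCCCCCCC(O)C(OCc1ccccc1)C(C)=O
F10 | step 3 | 3-(benzyloxy)-2-oxoheptacosan-4-yl methanesulfonate | CCCCCCCCCCCCCCCCCCCCCCCC(OS(C)(=O)=O)C(OCc1ccccc1)C(C)=O
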